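**Retrosynthetic overview**
- Target ⇒ an aryl iodide carrying an open-chain 3,5-dioxo ester, plus myrcene. One palladium-catalysed operation closes the pyrone ring (ester to lactone) and the dihydrofuran ring (aryl–C and O–C bonds across the vinyl group of the diene), setting C2 as R.
- That iodide ⇒ iodinated 2,4,6-trihydroxyacetophenone + a one-carbon iminium salt + methyl 4-methyl-3,5-dioxoheptanoate (methylene bridge by Mannich/Michael coupling).
- Iodoarene ⇒ 2,4,6-trihydroxyacetophenone; dioxo ester ⇒ methyl 3-oxopentanoate dianion + propanoyl Weinreb amide.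
- Ring order: the benzene ring is bought; the pyrone ring and the dihydrofuran ring are both formed in the last step.

Assumption: the antipode of the chiral ligand in step 4 is the one that delivers the (2R) product, to be confirmed on model iodide 5 before use; the mirror-image ligand would give (2S).

Step 1
Reactants: 1 methyl 3-oxopentanoate; 2 N-methoxy-N-methylpropanamide
Product: 3 methyl 4-methyl-3,5-dioxoheptanoate
Conditions: LiN(i-Pr)2 (2.1 equiv), THF, −78 → 0 °C; then 2, −78 °C → rt; 1 M HCl
Reagents that add atoms: none
Why: Claisen-type γ-acylation of a β-keto ester dianion (Huckin–Weiler chemistry), in which the more basic γ-carbanion attacks the Weinreb amide and the chelated tetrahedral adduct survives until the acid quench, preventing over-addition; the new CH(CH3) centre is freely epimerizable and of no consequence.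

Step 2
Reactants: 4 1-(2,4,6-trihydroxyphenyl)ethan-1-one
Product: 5 1-(2,4,6-trihydroxy-3-iodophenyl)ethan-1-one
Conditions: N-iodosuccinimide (1.0 equiv), MeCN, −20 → 0 °C, dark
Reagents that add atoms: N-iodosuccinimide, IN1C(=O)CCC1=O
Why: Electrophilic aromatic substitution on the phloroglucinol ring, whose two free positions are equivalent; one equivalent of reagent at low temperature stops at the mono-iodide because the first iodine lowers the nucleophilicity of the ring.

Step 3
Reactants: 3 methyl 4-methyl-3,5-dioxoheptanoate; 5 1-(2,4,6-trihydroxy-3-iodophenyl)ethan-1-one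
Product: 7 methyl 2-[(3-acetyl-2,4,6-trihydroxy-5-iodophenyl)methyl]-4-methyl-3,5-dioxoheptanoate, via methylidene dioxo ester 6 (not isolated)
Conditions: 3 (1.2 equiv), Eschenmoser's salt (1.05 equiv), MeCN/CH2Cl2, 0 °C → rt, 30 min; then 5 (1.0 equiv), 40 °C, 12 h
Reagents that add atoms: Eschenmoser's salt (N,N-dimethylmethylideneammonium iodide), C=[N+](C)C.[I-]
Why: Mannich condensation followed by loss of dimethylamine can only occur at the C2 methylene of 3 (the C4 methine has no second hydrogen), giving Michael acceptor 6, which is captured by Friedel–Crafts-type conjugate addition of the single free ring carbon of 5; both new CH centres are epimerizable and are erased when the pyrone forms.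

Step 4
Reactants: 7 methyl 2-[(3-acetyl-2,4,6-trihydroxy-5-iodophenyl)methyl]-4-methyl-3,5-dioxoheptanoate; 8 myrcene (7-methyl-3-methylideneocta-1,6-diene)
Product: 10 3-{[(2R)-5-acetyl-4,6-dihydroxy-2-(6-methylhepta-1,5-dien-2-yl)-2,3-dihydro-1-benzofuran-7-yl]methyl}-6-ethyl-4-hydroxy-5-methyl-2H-pyran-2-one (the target), via iodoaryl pyrone 9 (not isolated)
Conditions: 8 (4 equiv), Pd2(dba)3·CHCl3 (5 mol %), chiral sulfinamide–monophosphine ligand (TY-Phos type, 12 mol %), K2CO3 (3 equiv), 1,4-dioxane, 90 °C, 18 h
Reagents that add atoms: none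
Why: Proposed new method: under K2CO3 at 90 °C the enolate oxygen of the 5-oxo group of 7 attacks the methyl ester to close the 4-hydroxy-2-pyrone (9), while in the same flask the C–I bond adds oxidatively to zerovalent palladium, the aryl–palladium species inserts the unsubstituted vinyl end of 8 to give a 2-substituted π-allyl complex, and the more acidic, non-chelated phenoxide para to the acetyl group attacks the internal allyl carbon 5-exo under control of the chiral ligand, setting C2 as R; the closest known chemistry is the Larock heteroannulation of o-iodophenols with 1,3-dienes in its enantioselective Heck/Tsuji–Trost form, combined with base-mediated lactonization of 3,5-dioxo esters to 4-hydroxy-2-pyrones.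

**Compound list**
1 | methyl 3-oxopentanoate | CCC(=O)CC(=O)OC | starting material
2 | N-methoxy-N-methylpropanamide | CCC(=O)N(C)OC | starting material
3 | methyl 4-methyl-3,5-dioxoheptanoate (racemic, enolizable) | CCC(=O)C(C)C(=O)CC(=O)OC | intermediate
4 | 1-(2,4,6-trihydroxyphenyl)ethan-1-one | CC(=O)c1c(O)cc(O)cc1O | starting material
5 | 1-(2,4,6-trihydroxy-3-iodophenyl)ethan-1-one | CC(=O)c1c(O)cc(O)c(I)c1O | intermediate
6 | methyl 4-methyl-2-methylidene-3,5-dioxoheptanoate | CCC(=O)C(C)C(=O)C(=C)C(=O)OC | intermediate
7 | methyl 2-[(3-acetyl-2,4,6-trihydroxy-5-iodophenyl)methyl]-4-methyl-3,5-dioxoheptanoate (mixture of epimers at the two enolizable CH centres) | CCC(=O)C(C)C(=O)C(Cc1c(O)c(I)c(O)c(C(C)=O)c1O)C(=O)OC | intermediate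
8 | myrcene (7-methyl-3-methylideneocta-1,6-diene) | C=CC(=C)CCC=C(C)C | starting material
9 | 3-[(3-acetyl-2,4,6-trihydroxy-5-iodophenyl)methyl]-6-ethyl-4-hydroxy-5-methyl-2H-pyran-2-one | CC(=O)c1c(O)c(I)c(O)c(Cc2c(O)c(C)c(CC)oc2=O)c1O | intermediate
10 | 3-{[(2R)-5-acetyl-4,6-dihydroxy-2-(6-methylhepta-1,5-dien-2-yl)-2,3-dihydro-1-benzofuran-7-yl]methyl}-6-ethyl-4-hydroxy-5-methyl-2H-pyran-2-one | C=C(CCC=C(C)C)[C@H]1Cc2c(O)c(C(C)=O)c(O)c(Cc3c(O)c(C)c(CC)oc3=O)c2O1 | target

**Totals**
Total steps: 4. Longest linear sequence: 3 steps (1 → 3 → 7 → 10, or 4 → 5 → 7 → 10).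

**Steps most likely to fail, with fallbacks**

Step 4. The risks are sequestration of palladium by the dioxo ester, closure through the phenol ortho to the acetyl group instead of the para one, carbon attack on the π-allyl complex, and insufficient ee on so crowded a substrate. The fallback separates and reorders the two ring closures. It sets out from 5 and 8: the same kind of palladium-catalysed diene heteroannulation is run on the simple iodide, where no dioxo ester is present, to give 1-[(2R)-4,6-dihydroxy-2-(6-methylhepta-1,5-dien-2-yl)-2,3-dihydro-1-benzofuran-5-yl]ethan-1-one F1, whose ee and regiochemistry can be secured before anything else is attached. F1 is then bridged at its only free ring carbon with 3 and Eschenmoser's salt to give methyl 2-{[(2R)-5-acetyl-4,6-dihydroxy-2-(6-methylhepta-1,5-dien-2-yl)-2,3-dihydro-1-benzofuran-7-yl]methyl}-4-methyl-3,5-dioxoheptanoate F2. The pyrone is closed last with DBU in toluene at 80 °C, which comes back to the route at 10.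

Step 3. The risks are attack at the C4 methine of 3 instead of C2, self-condensation of 6, and hemiketal or chromene formation between the new ketone and an ortho phenol. The fallback sets out from 3 and closes the ring before the coupling: DBU in toluene at 80 °C gives 6-ethyl-4-hydroxy-5-methyl-2H-pyran-2-one F3, whose C3 is the only nucleophilic carbon. F3 is coupled with 5 and Eschenmoser's salt in the manner used for methylene-bridged phloroglucinol–pyrone pairs. This comes back to the route at 9, which is then isolated and submitted to the step 4 conditions, where only the dihydrofuran ring has to close.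

Step 2. The risks are over-iodination to the di-iodide and loss of iodine from the electron-rich ring on handling. The fallback postpones the halogenation until only one nucleophilic position is left. It sets out from 4 (2 equiv, to suppress double bridging), which is bridged first with 3 and Eschenmoser's salt to give methyl 2-[(3-acetyl-2,4,6-trihydroxyphenyl)methyl]-4-methyl-3,5-dioxoheptanoate F4. F4 is lactonized with DBU to 3-[(3-acetyl-2,4,6-trihydroxyphenyl)methyl]-6-ethyl-4-hydroxy-5-methyl-2H-pyran-2-one F5. F5 has a single ring CH and no enolizable dicarbonyl CH, so N-iodosuccinimide gives the mono-iodide cleanly. This comes back to the route at 9.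

Further compounds
F1 | step 4 | 1-[(2R)-4,6-dihydroxy-2-(6-methylhepta-1,5-dien-2-yl)-2,3-dihydro-1-benzofuran-5-yl]ethan-1-one | C=C(CCC=C(C)C)[C@H]1Cc2c(O)c(C(C)=O)c(O)cc2O1
F2 | step 4 | methyl 2-{[(2R)-5-acetyl-4,6-dihydroxy-2-(6-methylhepta-1,5-dien-2-yl)-2,3-dihydro-1-benzofuran-7-yl]methyl}-4-methyl-3,5-dioxoheptanoate | C=C(CCC=C(C)C)[C@H]1Cc2c(O)c(C(C)=O)c(O)c(CC(C(=O)OC)C(=O)C(C)C(=O)CC)c2O1
F3 | step 3 | 6-ethyl-4-hydroxy-5-methyl-2H-pyran-2-one | CCc1oc(=O)cc(O)c1C
F4 | step 2 | methyl 2-[(3-acetyl-2,4,6-trihydroxyphenyl)methyl]-4-methyl-3,5-dioxoheptanoate | CCC(=O)C(C)C(=O)C(Cc1c(O)cc(O)c(C(C)=O)c1O)C(=O)OC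
F5 | step 2 | 3-[(3-acetyl-2,4,6-trihydroxyphenyl)methyl]-6-ethyl-4-hydroxy-5-methyl-2H-pyran-2-one | CC(=O)c1c(O)cc(O)c(Cc2c(O)c(C)c(CC)oc2=O)c1O
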